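**Plan**

- Retrosynthesis: the three acyl C–O bonds are cut first (O8 methacrylate, O9 acetate, lactone C12–O6). Then ring bond C6–C7 is cut while C4 and C9 are joined (retro anionic oxy-Cope), which contracts the cyclodecadiene to a 1,6-dialkenylcyclohex-2-en-1-ol. This is cut at C8–C9 into a cyclohexenone and a dienyl unit.
- Enabling feature: the arc C9–C10(=C1)–C2–C3–C4 holds the one ring-cis olefin (the C1=C10 enal double bond), so with a C4–C9 bond it is a cyclohexene. C9 carries oxygen, and the E-C4=C5 olefin and the C6–C7 bond are the footprint of a [3,3] shift.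
- Forward order: six-membered ring (C9, C10, C1–C4, with C14, C15 and a C5=C6 silyl enol ether) → addition of the C7/C8/C11–C13 dienyl unit at C9 → ring expansion 6 → 10 with in-flask C8 oxygenation → esters → lactone and enal in one final oxidation.
- Stereochemistry: one catalytic asymmetric allylation sets the C4 quaternary centre (S). It is consumed in the key step, and its chirality is relayed through a chair transition state to C6 and C7. C8 follows from kinetic protonation of an enol ether on the exposed ring face, C9 from a CBS reduction.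

Key step: step 10

Remark: carbons carry germacrane numbers throughout (ring C1–C10; C15 = methyl on C4; C11 on C7 carries C12 and C13; C14 on C10). "Ring-cis" for C1=C10 means C2 and C9 on the same side.

**Route**

Step 1
Reactants: 1 2-methylcyclohexanone
Product: 2 trimethyl[(2-methylcyclohex-1-en-1-yl)oxy]silane
Conditions: TMSCl, NaI, Et3N, MeCN, rt; fractional distillation
Reagents that add atoms: chlorotrimethylsilane C[Si](C)(C)Cl
Why: Equilibrating silylation (TMSI formed in situ, amine base) should favour the more substituted silyl enol ether, a standard thermodynamic enol silane synthesis; no stereocentre is formed.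

Step 2
Reactants: 2 trimethyl[(2-methylcyclohex-1-en-1-yl)oxy]silane; 3 diallyl carbonate
Product: 4 (S)-2-allyl-2-methylcyclohexan-1-one
Conditions: Pd2(dba)3 (cat.), (S)-t-Bu-PHOX (cat.), Bu4N Ph3SiF2 (substoichiometric), THF, 25 °C
Reagents that add atoms: none
Why: Fluoride-initiated Pd-catalysed asymmetric allylic alkylation of the enolate (Tsuji–Trost type, PHOX ligand) forms the α-quaternary centre, the (S)-ligand being expected to give the (S)-ketone; this is the only external source of chirality.

Step 3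
Reactants: 4 (S)-2-allyl-2-methylcyclohexan-1-one
Product: 6 (S)-6-allyl-6-methylcyclohex-2-en-1-one, via lithium enolate 5 (not isolated)
Conditions: LDA, THF, −78 °C; then N-tert-butylbenzenesulfinimidoyl chloride, −78 °C
Reagents that add atoms: none
Why: Mukaiyama dehydrogenation: only the CH2 side can be enolised, the enolate is sulfenylated at carbon and syn-elimination gives the enone at low temperature without touching the allyl group or the quaternary centre.

Step 4
Reactants: 6 (S)-6-allyl-6-methylcyclohex-2-en-1-one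
Product: 7 (S)-6-allyl-2-(hydroxymethyl)-6-methylcyclohex-2-en-1-one
Conditions: aq. CH2O, DMAP (cat.), THF–H2O, rt
Reagents that add atoms: formaldehyde C=O
Why: Morita–Baylis–Hillman reaction of a cyclohexenone with formaldehyde puts C14 on the enone α-carbon (C10); the quaternary α′-carbon excludes competing aldol chemistry.

Step 5
Reactants: 7 (S)-6-allyl-2-(hydroxymethyl)-6-methylcyclohex-2-en-1-one
Product: 8 2-[(1S)-3-(hydroxymethyl)-1-methyl-2-oxocyclohex-3-en-1-yl]acetaldehyde
Conditions: OsO4 (cat.), NaIO4, 2,6-lutidine, dioxane–H2O, rt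
Reagents that add atoms: sodium periodate [Na+].[O-]I(=O)(=O)=O (oxygen source, relayed by catalytic osmium tetroxide O=[Os](=O)(=O)=O)
Why: Lemieux–Johnson cleavage is selective for the electron-rich terminal olefin over the electron-poor trisubstituted enone olefin and removes one carbon to give the C6 aldehyde.

Step 6
Reactants: 8 2-[(1S)-3-(hydroxymethyl)-1-methyl-2-oxocyclohex-3-en-1-yl]acetaldehyde
Product: 9 (S)-6-[(E)-2-(tert-butyldimethylsilyloxy)ethenyl]-2-[(tert-butyldimethylsilyloxy)methyl]-6-methylcyclohex-2-en-1-one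
Conditions: TBSOTf (excess), Et3N, CH2Cl2, −78 → 0 °C; chromatography on Et3N-deactivated silica
Reagents that add atoms: tert-butyldimethylsilyl triflate CC(C)(C)[Si](C)(C)OS(=O)(=O)C(F)(F)F
Why: Soft enolisation (R3SiOTf/amine) silylates the primary alcohol and converts the aldehyde, the only enolisable carbonyl because C4 is quaternary, into its silyl enol ether; the E isomer should predominate since the Z isomer would place OTBS cis to the quaternary carbon.

Step 7
Reactants: 10 2-bromoprop-2-en-1-ol
Product: 11 [(2-bromoprop-2-en-1-yl)oxy](tert-butyl)dimethylsilane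
Conditions: TBSCl, imidazole, CH2Cl2, 0 °C → rt
Reagents that add atoms: tert-butyldimethylsilyl chloride CC(C)(C)[Si](C)(C)Cl
Why: Standard silylation of a primary alcohol.

Step 8
Reactants: 11 [(2-bromoprop-2-en-1-yl)oxy](tert-butyl)dimethylsilane; 12 (E)-1,2-bis(tributylstannyl)ethene
Product: 13 (E)-tert-butyldimethyl{[2-methylidene-4-(tributylstannyl)but-3-en-1-yl]oxy}silane
Conditions: Pd(PPh3)4 (cat.), 12 in excess, toluene, 90 °C
Reagents that add atoms: none
Why: Stille coupling of the vinyl bromide at one tin terminus of the distannane proceeds with retention and leaves an (E)-alkenylstannane carrying C7, C8 and C11–C13.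

Step 9
Reactants: 13 (E)-tert-butyldimethyl{[2-methylidene-4-(tributylstannyl)but-3-en-1-yl]oxy}silane; 9 (S)-6-[(E)-2-(tert-butyldimethylsilyloxy)ethenyl]-2-[(tert-butyldimethylsilyloxy)methyl]-6-methylcyclohex-2-en-1-one
Product: 16 (1R,6S)-1-[(1E)-3-{[(tert-butyldimethylsilyl)oxy]methyl}buta-1,3-dien-1-yl]-6-[(E)-2-(tert-butyldimethylsilyloxy)ethenyl]-2-{[(tert-butyldimethylsilyl)oxy]methyl}-6-methylcyclohex-2-en-1-ol, via dienyllithium 14 (not isolated), via dienylcerium dichloride 15 (not isolated)
Conditions: 13, n-BuLi, THF, −78 °C; CeCl3, −78 °C; then 9, −78 °C; aq. NH4Cl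
Reagents that add atoms: none
Why: Tin–lithium exchange with retention, transmetalation to the weakly basic organocerium and 1,2-addition to the hindered enone carbonyl; Felkin–Anh-type attack anti to the larger and better σ-accepting silyloxyvinyl group on the neighbouring quaternary carbon (i.e. on the methyl face) should give the trans-1,6-dialkenyl carbinol with the new centre (1R).

Step 10
Reactants: 16 (1R,6S)-1-[(1E)-3-{[(tert-butyldimethylsilyl)oxy]methyl}buta-1,3-dien-1-yl]-6-[(E)-2-(tert-butyldimethylsilyloxy)ethenyl]-2-{[(tert-butyldimethylsilyl)oxy]methyl}-6-methylcyclohex-2-en-1-ol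
Product: 19 (6R,7R,8R)-6,12,14-tris(tert-butyldimethylsilyloxy)-8-hydroxygermacra-1(10)Z,4E,11(13)-trien-9-one, via potassium alkoxide 17 (not isolated), via ring-expanded potassium enolate 18 (not isolated)
Conditions: KHMDS, 18-crown-6, THF, 0 °C → rt; then 2-(phenylsulfonyl)-3-phenyloxaziridine, −78 °C; aq. NH4Cl
Reagents that add atoms: 2-(phenylsulfonyl)-3-phenyloxaziridine O=S(=O)(c1ccccc1)N1OC1c1ccccc1
Why: Alkoxide 17 undergoes an alkoxide-accelerated [3,3]-sigmatropic shift (anionic oxy-Cope) in which C4–C9 breaks and C6–C7 forms; the closest known reaction is the ring expansion of 1,6-dialkenylcyclohex-2-en-1-olates to cyclodeca-2,6-dienones, followed here by in-flask hydroxylation of the enolate with a sulfonyloxaziridine. The ten-membered ring is not closed end to end but arises by four-carbon ring expansion of the cyclohexene through a chair in which both ring bonds (C9–C10, C4–C3) and both terminal substituents (OTBS on C6, the C11 residue on C7) are equatorial while O− and CH3 are axial. C6 and C7 are set together by this chair from the two E olefins and the (S) quaternary centre C4, which is consumed (self-immolative chirality transfer) and gives the trans relationship of O6 and C11 with the absolute configuration of the target; the same chair makes C4=C5 E, and C1=C10 stays ring-cis because it was the cyclohexene double bond. C8 is hydroxylated on the exposed face of enolate 18 (anti to the new C6–C7 bond), but this configuration is not relied upon because step 12 resets it. The step needs chair over boat and [3,3] over fragmentation or [1,3] shift: the trans-diequatorial dialkenyl arrangement of 16 admits only one chair, and the E enol ether keeps its silyl group away from the alkoxide.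

Step 11
Reactants: 19 (6R,7R,8R)-6,12,14-tris(tert-butyldimethylsilyloxy)-8-hydroxygermacra-1(10)Z,4E,11(13)-trien-9-one
Product: 20 (6R,7R,8R)-6,12,14-tris(tert-butyldimethylsilyloxy)-9-oxogermacra-1(10)Z,4E,11(13)-trien-8-yl 2-methylprop-2-enoate
Conditions: methacrylic anhydride, Et3N, DMAP (cat.), CH2Cl2, 0 °C
Reagents that add atoms: methacrylic anhydride C=C(C)C(=O)OC(=O)C(C)=C
Why: DMAP-catalysed acylation of the secondary α-hydroxy ketone installs the C8 ester; any epimerisation at C8 is harmless because both epimers converge in step 12.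

Step 12
Reactants: 20 (6R,7R,8R)-6,12,14-tris(tert-butyldimethylsilyloxy)-9-oxogermacra-1(10)Z,4E,11(13)-trien-8-yl 2-methylprop-2-enoate
Product: 22 (6R,7R,8S)-6,12,14-tris(tert-butyldimethylsilyloxy)-9-oxogermacra-1(10)Z,4E,11(13)-trien-8-yl 2-methylprop-2-enoate, via trimethylsilyl enol ether 21 (not isolated)
Conditions: TMSOTf, Et3N, CH2Cl2, −78 → 0 °C; then CSA (cat.), THF–H2O, −20 °C
Reagents that add atoms: none
Why: Soft enolisation can only go toward C8 (C10 is sp2), and kinetic C-protonation during acid hydrolysis of the enol silane should occur on the exposed face anti to the C6–C7 bond, the same face oxygen used in step 10, so the ester oxygen ends in the in-plane outward position, i.e. (8S); A(1,3) strain keeps H7 in the enol plane and thereby defines that face.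

Step 13
Reactants: 22 (6R,7R,8S)-6,12,14-tris(tert-butyldimethylsilyloxy)-9-oxogermacra-1(10)Z,4E,11(13)-trien-8-yl 2-methylprop-2-enoate
Product: 23 (6R,7R,8S,9S)-6,12,14-tris(tert-butyldimethylsilyloxy)-9-hydroxygermacra-1(10)Z,4E,11(13)-trien-8-yl 2-methylprop-2-enoate
Conditions: (S)-Me-CBS oxazaborolidine, catecholborane, toluene, −78 °C
Reagents that add atoms: none
Why: Corey–Bakshi–Shibata 1,2-reduction of the enone with the alkenyl carbon C10 as the large group should give the (9S) allylic alcohol; substrate bias (Cornforth arrangement of C8–O and C9=O, peripheral hydride attack) points the same way, and the methacrylate is inert to catecholborane.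

Step 14
Reactants: 23 (6R,7R,8S,9S)-6,12,14-tris(tert-butyldimethylsilyloxy)-9-hydroxygermacra-1(10)Z,4E,11(13)-trien-8-yl 2-methylprop-2-enoate
Product: 24 (6R,7R,8S,9S)-9-acetoxy-6,12,14-tris(tert-butyldimethylsilyloxy)germacra-1(10)Z,4E,11(13)-trien-8-yl 2-methylprop-2-enoate
Conditions: Ac2O, pyridine, DMAP (cat.), CH2Cl2, 0 °C → rt
Reagents that add atoms: acetic anhydride CC(=O)OC(C)=O
Why: Standard acetylation of the only free hydroxyl; O8 and O9 are differentiated because they entered the molecule at different stages.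

Step 15
Reactants: 24 (6R,7R,8S,9S)-9-acetoxy-6,12,14-tris(tert-butyldimethylsilyloxy)germacra-1(10)Z,4E,11(13)-trien-8-yl 2-methylprop-2-enoate
Product: 25 (6R,7S,8S,9S)-9-acetoxy-6,12,14-trihydroxygermacra-1(10)Z,4E,11(13)-trien-8-yl 2-methylprop-2-enoate
Conditions: HF·pyridine, pyridine, THF, 0 °C → rt
Reagents that add atoms: none
Why: Buffered HF·pyridine should cleave all three silyl ethers under weakly acidic conditions in which the acetate and methacrylate neither hydrolyse nor migrate.

Step 16
Reactants: 25 (6R,7S,8S,9S)-9-acetoxy-6,12,14-trihydroxygermacra-1(10)Z,4E,11(13)-trien-8-yl 2-methylprop-2-enoate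
Product: 26 (6R,7S,8S,9S)-9-acetoxy-8-(methacryloyloxy)-14-oxogermacra-1(10)E,4E,11(13)-trien-12,6-olide (CNP0403553.1)
Conditions: TEMPO (cat.), PhI(OAc)2, CH2Cl2, rt
Reagents that add atoms: none
Why: TEMPO/PhI(OAc)2 oxidises primary allylic alcohols selectively: C14–OH gives the enal, and C12–OH gives the 2-substituted acrolein, which is trapped by the C6 hydroxyl as a lactol and oxidised on to the α-methylene-γ-lactone (oxidative lactonisation of a 1,4-diol); no stereocentre is touched.

**Compound list**

1 | 2-methylcyclohexanone | CC1CCCCC1=O | starting material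
2 | trimethyl[(2-methylcyclohex-1-en-1-yl)oxy]silane | CC1=C(O[Si](C)(C)C)CCCC1 | intermediate
3 | diallyl carbonate | C=CCOC(=O)OCC=C | starting material
4 | (S)-2-allyl-2-methylcyclohexan-1-one | C=CC[C@]1(C)CCCCC1=O | intermediate
5 | lithium (S)-6-allyl-6-methylcyclohex-1-en-1-olate | C=CC[C@]1(C)CCCC=C1[O-].[Li+] | intermediate
6 | (S)-6-allyl-6-methylcyclohex-2-en-1-one | C=CC[C@]1(C)CCC=CC1=O | intermediate
7 | (S)-6-allyl-2-(hydroxymethyl)-6-methylcyclohex-2-en-1-one | C=CC[C@]1(C)CCC=C(CO)C1=O | intermediate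
8 | 2-[(1S)-3-(hydroxymethyl)-1-methyl-2-oxocyclohex-3-en-1-yl]acetaldehyde | O=CC[C@]1(C)CCC=C(CO)C1=O | intermediate
9 | (S)-6-[(E)-2-(tert-butyldimethylsilyloxy)ethenyl]-2-[(tert-butyldimethylsilyloxy)methyl]-6-methylcyclohex-2-en-1-one | CC(C)(C)[Si](C)(C)O/C=C/[C@]1(C)CCC=C(CO[Si](C)(C)C(C)(C)C)C1=O | intermediate
10 | 2-bromoprop-2-en-1-ol | C=C(Br)CO | starting material
11 | [(2-bromoprop-2-en-1-yl)oxy](tert-butyl)dimethylsilane | C=C(Br)CO[Si](C)(C)C(C)(C)C | intermediate
12 | (E)-1,2-bis(tributylstannyl)ethene | CCCC[Sn](CCCC)(CCCC)/C=C/[Sn](CCCC)(CCCC)CCCC | starting material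
13 | (E)-tert-butyldimethyl{[2-methylidene-4-(tributylstannyl)but-3-en-1-yl]oxy}silane | C=C(CO[Si](C)(C)C(C)(C)C)/C=C/[Sn](CCCC)(CCCC)CCCC | intermediate
14 | (E)-[3-(tert-butyldimethylsilyloxymethyl)buta-1,3-dien-1-yl]lithium | [Li]/C=C/C(=C)CO[Si](C)(C)C(C)(C)C | intermediate
15 | (E)-[3-(tert-butyldimethylsilyloxymethyl)buta-1,3-dien-1-yl]cerium dichloride | Cl[Ce](Cl)/C=C/C(=C)CO[Si](C)(C)C(C)(C)C | intermediate
16 | (1R,6S)-1-[(1E)-3-{[(tert-butyldimethylsilyl)oxy]methyl}buta-1,3-dien-1-yl]-6-[(E)-2-(tert-butyldimethylsilyloxy)ethenyl]-2-{[(tert-butyldimethylsilyl)oxy]methyl}-6-methylcyclohex-2-en-1-ol | CC(C)(C)[Si](C)(C)O/C=C/[C@]1(C)CCC=C(CO[Si](C)(C)C(C)(C)C)[C@@]1(O)/C=C/C(=C)CO[Si](C)(C)C(C)(C)C | intermediate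
17 | potassium alkoxide of 16 | CC(C)(C)[Si](C)(C)O/C=C/[C@]1(C)CCC=C(CO[Si](C)(C)C(C)(C)C)[C@@]1([O-])/C=C/C(=C)CO[Si](C)(C)C(C)(C)C.[K+] | intermediate
18 | potassium (6R,7S,8Z)-6,12,14-tris(tert-butyldimethylsilyloxy)germacra-1(10)Z,4E,8,11(13)-tetraen-9-olate | [K+].[O-]/C1=C\[C@@H](C(=C)CO[Si](C)(C)C(C)(C)C)[C@H](O[Si](C)(C)C(C)(C)C)/C=C(\C)CC/C=C1/CO[Si](C)(C)C(C)(C)C | intermediate
19 | (6R,7R,8R)-6,12,14-tris(tert-butyldimethylsilyloxy)-8-hydroxygermacra-1(10)Z,4E,11(13)-trien-9-one | O[C@@H]1[C@@H](C(=C)CO[Si](C)(C)C(C)(C)C)[C@H](O[Si](C)(C)C(C)(C)C)/C=C(\C)CC/C=C(/CO[Si](C)(C)C(C)(C)C)C1=O | intermediate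
20 | (6R,7R,8R)-6,12,14-tris(tert-butyldimethylsilyloxy)-9-oxogermacra-1(10)Z,4E,11(13)-trien-8-yl 2-methylprop-2-enoate | C=C(C)C(=O)O[C@@H]1[C@@H](C(=C)CO[Si](C)(C)C(C)(C)C)[C@H](O[Si](C)(C)C(C)(C)C)/C=C(\C)CC/C=C(/CO[Si](C)(C)C(C)(C)C)C1=O | intermediate
21 | (6R,7S)-6,12,14-tris(tert-butyldimethylsilyloxy)-9-(trimethylsilyloxy)germacra-1(10)Z,4E,8,11(13)-tetraen-8-yl 2-methylprop-2-enoate (C8=C9 geometry not defined) | C=C(C)C(=O)OC1=C(O[Si](C)(C)C)/C(CO[Si](C)(C)C(C)(C)C)=C\CC/C(C)=C/[C@@H](O[Si](C)(C)C(C)(C)C)[C@@H]1C(=C)CO[Si](C)(C)C(C)(C)C | intermediate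
22 | (6R,7R,8S)-6,12,14-tris(tert-butyldimethylsilyloxy)-9-oxogermacra-1(10)Z,4E,11(13)-trien-8-yl 2-methylprop-2-enoate | C=C(C)C(=O)O[C@H]1[C@@H](C(=C)CO[Si](C)(C)C(C)(C)C)[C@H](O[Si](C)(C)C(C)(C)C)/C=C(\C)CC/C=C(/CO[Si](C)(C)C(C)(C)C)C1=O | intermediate
23 | (6R,7R,8S,9S)-6,12,14-tris(tert-butyldimethylsilyloxy)-9-hydroxygermacra-1(10)Z,4E,11(13)-trien-8-yl 2-methylprop-2-enoate | C=C(C)C(=O)O[C@H]1[C@@H](C(=C)CO[Si](C)(C)C(C)(C)C)[C@H](O[Si](C)(C)C(C)(C)C)/C=C(\C)CC/C=C(/CO[Si](C)(C)C(C)(C)C)[C@@H]1O | intermediate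
24 | (6R,7R,8S,9S)-9-acetoxy-6,12,14-tris(tert-butyldimethylsilyloxy)germacra-1(10)Z,4E,11(13)-trien-8-yl 2-methylprop-2-enoate | C=C(C)C(=O)O[C@H]1[C@@H](C(=C)CO[Si](C)(C)C(C)(C)C)[C@H](O[Si](C)(C)C(C)(C)C)/C=C(\C)CC/C=C(/CO[Si](C)(C)C(C)(C)C)[C@@H]1OC(C)=O | intermediate
25 | (6R,7S,8S,9S)-9-acetoxy-6,12,14-trihydroxygermacra-1(10)Z,4E,11(13)-trien-8-yl 2-methylprop-2-enoate | C=C(C)C(=O)O[C@H]1[C@@H](C(=C)CO)[C@H](O)/C=C(\C)CC/C=C(/CO)[C@@H]1OC(C)=O | intermediate
26 | (6R,7S,8S,9S)-9-acetoxy-8-(methacryloyloxy)-14-oxogermacra-1(10)E,4E,11(13)-trien-12,6-olide (ring-cis C1=C10) | C=C(C)C(=O)O[C@H]1[C@H]2C(=C)C(=O)O[C@@H]2/C=C(\C)CC/C=C(/C=O)[C@@H]1OC(C)=O | target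

**Count**

Total steps: 16. Longest linear sequence: 14 (steps 1–6 and 9–16).

**Steps most likely to fail**

Step 10. The alkoxide may cleave heterolytically at C4–C9 and recombine without stereocontrol ([1,3] shift), or react through a boat and erode the C6/C7 relationship; the crowded enolate may also resist clean oxidation in the basic medium. The fallback leaves the anionic manifold. It sets out from 16 and comes back at 18 and thus 19. Carbinol 16 is silylated (TMSOTf, 2,6-lutidine, CH2Cl2, −78 °C) to the trimethylsilyl ether F1. Heating F1 in degassed toluene in a base-washed sealed tube (about 190 °C) should bring about the charge-neutral siloxy-Cope shift, in which C–C heterolysis is not available, and give the ring-expanded trimethylsilyl enol ether F2. KOt-Bu in THF at −78 °C then releases potassium enolate 18 free of crown ether, which is hydroxylated with the oxaziridine as before.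

Step 12. The C-protonation may discriminate poorly between the two faces of the enol ether, so that both C8 epimers form. The fallback moves the source of the C8 configuration from the macrocycle to the reagent. It sets out from 21, isolated after non-aqueous work-up, and comes back at 22. The enol ether is protonated with a stoichiometric Lewis acid-assisted chiral Brønsted acid (SnCl4·BINOL, toluene, −78 °C), the BINOL antipode being chosen to deliver the (8S) ketone. No new compound is made.

Step 9. The bulky alkenylcerium reagent may add with poor facial selectivity, or enolise the ketone at C2 instead of adding. The fallback replaces alkenylation by alkynylation and trans-hydrometalation. It sets out from 11 and 9 and comes back at 16. Bromide 11 is coupled with ethynyltrimethylsilane (Pd(PPh3)2Cl2, CuI, Et3N) to the silyl enyne F3, which K2CO3 in MeOH converts to the terminal enyne F4. Deprotonation with n-BuLi gives the lithium acetylide F5. This slim, strongly nucleophilic sp reagent adds to 9 (THF, −78 °C) with a different steric demand, giving the propargylic carbinol F6, whose C1 epimers can be separated if needed. Red-Al (THF, 0 °C → rt) then effects hydroxyl-directed trans-hydroalumination to the (E)-dienyl carbinol 16.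

Further compounds
F1 | step 10 | (1R,6S)-trimethylsilyl ether of 16 | CC(C)(C)[Si](C)(C)O/C=C/[C@]1(C)CCC=C(CO[Si](C)(C)C(C)(C)C)[C@@]1(O[Si](C)(C)C)/C=C/C(=C)CO[Si](C)(C)C(C)(C)C
F2 | step 10 | (6R,7S,8Z)-6,12,14-tris(tert-butyldimethylsilyloxy)-9-(trimethylsilyloxy)germacra-1(10)Z,4E,8,11(13)-tetraene | C[Si](C)(C)O/C1=C\[C@@H](C(=C)CO[Si](C)(C)C(C)(C)C)[C@H](O[Si](C)(C)C(C)(C)C)/C=C(\C)CC/C=C1/CO[Si](C)(C)C(C)(C)C
F0 | step 12 | none | none
F3 | step 9 | tert-butyldimethyl{[2-methylidene-4-(trimethylsilyl)but-3-yn-1-yl]oxy}silane | C=C(CO[Si](C)(C)C(C)(C)C)C#C[Si](C)(C)C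
F4 | step 9 | tert-butyldimethyl[(2-methylidenebut-3-yn-1-yl)oxy]silane | C=C(CO[Si](C)(C)C(C)(C)C)C#C
F5 | step 9 | [3-(tert-butyldimethylsilyloxymethyl)but-3-en-1-yn-1-yl]lithium | [Li]C#CC(=C)CO[Si](C)(C)C(C)(C)C
F6 | step 9 | (1S,6S)-1-[3-{[(tert-butyldimethylsilyl)oxy]methyl}but-3-en-1-yn-1-yl]-6-[(E)-2-(tert-butyldimethylsilyloxy)ethenyl]-2-{[(tert-butyldimethylsilyl)oxy]methyl}-6-methylcyclohex-2-en-1-ol | CC(C)(C)[Si](C)(C)O/C=C/[C@]1(C)CCC=C(CO[Si](C)(C)C(C)(C)C)[C@@]1(O)C#CC(=C)CO[Si](C)(C)C(C)(C)C
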